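Both C(=O)–Cα bonds of the two dihydrochalcone arms are disconnected. Each ketone carbon sits on a resorcinol ring (rings A) next to a 2-hydroxyl, and each Cα–Cβ pair can be read as a former vinyl group on the guaiacyl ring B or the catechol ring C. As a phenoxide, that ortho hydroxyl holds rhodium beside the formyl C–H of 2,4-dihydroxybenzaldehyde, so a single twofold hydroacylation should join two aldehyde molecules to a diaryl ether bis-styrene and complete the carbon skeleton. The bis-styrene carries one benzyl ether on ring C and comes from a selective benzylation, an SNAr diaryl ether synthesis and a double Wittig methylenation.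

Key step: step 4

Remark on the chemistry: rings A are the two 2,4-dihydroxyphenyl ketone rings, ring B is the methoxy-bearing ring and ring C is the ring carrying the free phenol of the diaryl ether. The more acidic 4-hydroxyl of 2,4-dihydroxybenzaldehyde is assumed to remain a spectator under catalytic K3PO4, because only the 2-phenoxide can chelate rhodium.

Step 1
Reactants: 1 3,4-dihydroxybenzaldehyde
Product: 2 4-(benzyloxy)-3-hydroxybenzaldehyde
Conditions: BnBr (1.0 equiv), NaHCO3 (1.5 equiv), DMF, 40 °C
Reagents that add atoms: benzyl bromide, BrCc1ccccc1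
Why: The 4-hydroxyl para to the formyl group is a vinylogous acid and the only phenol that NaHCO3 ionises to a useful extent, so the Williamson ether synthesis should alkylate O-4 and leave O-3 free.

Step 2
Reactants: 2 4-(benzyloxy)-3-hydroxybenzaldehyde; 3 4-fluoro-3-methoxybenzaldehyde
Product: 4 4-(benzyloxy)-3-(4-formyl-2-methoxyphenoxy)benzaldehyde
Conditions: K2CO3 (1.5 equiv), DMSO, 110 °C, N2
Reagents that add atoms: none
Why: The phenoxide of 2 should displace the fluoride para to the formyl group of 3 by nucleophilic aromatic substitution through a Meisenheimer anion stabilised by that aldehyde, and neither aldehyde has α-hydrogens for aldol side reactions.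

Step 3
Reactants: 4 4-(benzyloxy)-3-(4-formyl-2-methoxyphenoxy)benzaldehyde
Product: 7 1-(benzyloxy)-4-ethenyl-2-(4-ethenyl-2-methoxyphenoxy)benzene, via ring B vinyl aldehyde 5 (not isolated), via ring C vinyl aldehyde 6 (not isolated)
Conditions: Ph3PCH3Br (2.6 equiv), KOtBu (2.5 equiv), THF, 0 °C; then 4, 0 °C to rt
Reagents that add atoms: methyltriphenylphosphonium bromide, C[P+](c1ccccc1)(c1ccccc1)c1ccccc1.[Br-]
Why: Wittig methylenation by the unstabilised ylide should convert both non-enolisable aryl aldehydes one after the other, while the ethers are inert to the base and no alkene geometry arises.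

Step 4
Reactants: 7 1-(benzyloxy)-4-ethenyl-2-(4-ethenyl-2-methoxyphenoxy)benzene; 8 2,4-dihydroxybenzaldehyde (2.5 equiv)
Product: 11 3-[4-(benzyloxy)-3-{4-[3-(2,4-dihydroxyphenyl)-3-oxopropyl]-2-methoxyphenoxy}phenyl]-1-(2,4-dihydroxyphenyl)propan-1-one, via ring B monoketone 9 (not isolated), via ring C monoketone 10 (not isolated)
Conditions: [Rh(cod)Cl]2 (5 mol%), Ph2P(CH2)4PPh2 (10 mol%), K3PO4 (20 mol%), 1,4-dioxane, 80 °C, Ar
Reagents that add atoms: none
Why: K3PO4 turns the 2-hydroxyl of 8 into a phenoxide that binds monovalent rhodium, and oxidative addition of the neighbouring formyl C–H gives a five-membered acyl hydride chelate of trivalent rhodium that is held too rigidly to decarbonylate; a vinyl group of 7 then inserts into Rh–H and C–C reductive elimination forms the C(=O)–Cα bond, the cycle running once at each alkene through 9 or 10. The closest known reaction type is the rhodium-catalysed, chelation-assisted intermolecular hydroacylation of alkenes with salicylaldehydes. No ring is closed and no stereocentre is created. The selectivity needed is linear addition (acyl to the terminal carbon) at both vinylarenes, and this is the uncertain point, because a benzylic rhodium alkyl is electronically accessible. Hydride insertion is reversible and reductive elimination is turnover-limiting in this reaction class, so the wide-bite-angle bisphosphine, which crowds the metal, should favour elimination from the less hindered primary alkyl. On the substrate side, both positions flanking each vinyl group are C–H, so nothing on rings B and C can chelate rhodium towards the benzylic carbon, the benzyl ether stops the ring C phenol from competing as a phenoxide ligand, and the 4-hydroxyl of 8 cannot close a chelate.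

Step 5
Reactants: 11 3-[4-(benzyloxy)-3-{4-[3-(2,4-dihydroxyphenyl)-3-oxopropyl]-2-methoxyphenoxy}phenyl]-1-(2,4-dihydroxyphenyl)propan-1-one
Product: 12 verbenachalcone
Conditions: H2 (1 atm), 10% Pd/C, EtOAc, rt
Reagents that add atoms: none
Why: Catalytic hydrogenolysis on Pd/C should cleave the single aryl benzyl ether quickly in a neutral solvent, while the two electron-rich aryl ketones, each hydrogen-bonded to its ortho hydroxyl, are reduced much more slowly, so the reaction is stopped once 11 is consumed.

Compound list
1 | 3,4-dihydroxybenzaldehyde | O=Cc1ccc(O)c(O)c1 | starting material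
2 | 4-(benzyloxy)-3-hydroxybenzaldehyde | O=Cc1ccc(OCc2ccccc2)c(O)c1 | intermediate
3 | 4-fluoro-3-methoxybenzaldehyde | COc1cc(C=O)ccc1F | starting material
4 | 4-(benzyloxy)-3-(4-formyl-2-methoxyphenoxy)benzaldehyde | COc1cc(C=O)ccc1Oc1cc(C=O)ccc1OCc1ccccc1 | intermediate
5 | ring B vinyl aldehyde, 4-(benzyloxy)-3-(4-ethenyl-2-methoxyphenoxy)benzaldehyde | COc1cc(C=C)ccc1Oc1cc(C=O)ccc1OCc1ccccc1 | intermediate (not isolated)
6 | ring C vinyl aldehyde, 4-[2-(benzyloxy)-5-ethenylphenoxy]-3-methoxybenzaldehyde | COc1cc(C=O)ccc1Oc1cc(C=C)ccc1OCc1ccccc1 | intermediate (not isolated)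
7 | bis-styrene, 1-(benzyloxy)-4-ethenyl-2-(4-ethenyl-2-methoxyphenoxy)benzene | C=Cc1ccc(OCc2ccccc2)c(Oc2ccc(C=C)cc2OC)c1 | intermediate
8 | 2,4-dihydroxybenzaldehyde | O=Cc1ccc(O)cc1O | starting material
9 | ring B monoketone, 3-{4-[2-(benzyloxy)-5-ethenylphenoxy]-3-methoxyphenyl}-1-(2,4-dihydroxyphenyl)propan-1-one | COc1cc(CCC(=O)c2ccc(O)cc2O)ccc1Oc1cc(C=C)ccc1OCc1ccccc1 | intermediate (not isolated)
10 | ring C monoketone, 3-[4-(benzyloxy)-3-(4-ethenyl-2-methoxyphenoxy)phenyl]-1-(2,4-dihydroxyphenyl)propan-1-one | COc1cc(C=C)ccc1Oc1cc(CCC(=O)c2ccc(O)cc2O)ccc1OCc1ccccc1 | intermediate (not isolated)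
11 | verbenachalcone benzyl ether (benzyl on the ring C phenol), 3-[4-(benzyloxy)-3-{4-[3-(2,4-dihydroxyphenyl)-3-oxopropyl]-2-methoxyphenoxy}phenyl]-1-(2,4-dihydroxyphenyl)propan-1-one | COc1cc(CCC(=O)c2ccc(O)cc2O)ccc1Oc1cc(CCC(=O)c2ccc(O)cc2O)ccc1OCc1ccccc1 | intermediate
12 | verbenachalcone, 3-[3-{4-[3-(2,4-dihydroxyphenyl)-3-oxopropyl]-2-methoxyphenoxy}-4-hydroxyphenyl]-1-(2,4-dihydroxyphenyl)propan-1-one | COc1cc(CCC(=O)c2ccc(O)cc2O)ccc1Oc1cc(CCC(=O)c2ccc(O)cc2O)ccc1O | target

Total step count: 5
Longest linear sequence: 5 steps (1 → 2 → 4 → 7 → 11 → 12)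

Steps most likely to fail

Step 4. Hydride insertion may place rhodium on the benzylic carbon at one or both vinylarenes and lead to branched α-methyl ketones. With two sites, any shortfall in regiocontrol counts twice, and the second addition may also stall at 9 or 10. The fallback replaces the rhodium step by aldol chemistry; it sets out from dialdehyde 4 and comes back to the route at target 12. Dialdehyde 4 would be condensed twice with commercial 1-[2,4-bis(benzyloxy)phenyl]ethan-1-one (CC(=O)c1ccc(OCc2ccccc2)cc1OCc1ccccc1) under Claisen–Schmidt conditions (KOH, EtOH/THF, rt). This should pass through the ring B chalcone aldehyde F1 and the ring C chalcone aldehyde F2, neither isolated, to the E,E bis-chalcone F3. Hydrogenation of F3 (H2, 10% Pd/C, EtOAc/THF, rt) should then saturate both enone C=C bonds and cleave all five benzyl ethers in one operation to give 12; the partly reduced species of this last operation are not separate stages.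

Step 2. The methoxy group ortho to fluorine donates into the carbon under attack, so the addition–elimination may be slow, and at the temperatures then needed the aldehydes may degrade. The fallback changes the bond-forming mode to a copper-catalysed Ullmann-type C–O coupling; it sets out from phenol 2 and comes back at dialdehyde 4. Phenol 2 would be coupled with commercial 4-bromo-3-methoxybenzaldehyde (COc1cc(C=O)ccc1Br) using CuI, N,N-dimethylglycine and Cs2CO3 in 1,4-dioxane at 90 °C. It makes no compound outside the list.

Step 5. On prolonged exposure to hydrogen the benzylic ketones may be reduced to alcohols and further to methylene groups. The fallback removes the benzyl group by Lewis-acid dealkylation; it sets out from 11 and comes back at target 12. Compound 11 would be treated with BCl3 and pentamethylbenzene as cation scavenger in CH2Cl2 at −78 °C, conditions under which the aryl methyl ether and the ketones should survive. It makes no compound outside the list.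

Further compounds
F1 | step 4 | ring B chalcone aldehyde, 4-(benzyloxy)-3-(4-{(1E)-3-[2,4-bis(benzyloxy)phenyl]-3-oxoprop-1-en-1-yl}-2-methoxyphenoxy)benzaldehyde | COc1cc(/C=C/C(=O)c2ccc(OCc3ccccc3)cc2OCc2ccccc2)ccc1Oc1cc(C=O)ccc1OCc1ccccc1
F2 | step 4 | ring C chalcone aldehyde, 4-[2-(benzyloxy)-5-{(1E)-3-[2,4-bis(benzyloxy)phenyl]-3-oxoprop-1-en-1-yl}phenoxy]-3-methoxybenzaldehyde | COc1cc(C=O)ccc1Oc1cc(/C=C/C(=O)c2ccc(OCc3ccccc3)cc2OCc2ccccc2)ccc1OCc1ccccc1
F3 | step 4 | E,E bis-chalcone, (2E)-3-[4-(benzyloxy)-3-(4-{(1E)-3-[2,4-bis(benzyloxy)phenyl]-3-oxoprop-1-en-1-yl}-2-methoxyphenoxy)phenyl]-1-[2,4-bis(benzyloxy)phenyl]prop-2-en-1-one | COc1cc(/C=C/C(=O)c2ccc(OCc3ccccc3)cc2OCc2ccccc2)ccc1Oc1cc(/C=C/C(=O)c2ccc(OCc3ccccc3)cc2OCc2ccccc2)ccc1OCc1ccccc1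
F0 | step 2 | none | none
F0 | step 5 | none | none
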